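Remark on the chemistry (assumption): the cycloaddition in step 5 is taken to occur on the face of 2 opposite to the isopropenyl group; every absolute configuration below rests on this and on (S)-limonene of high enantiomeric purity.

## Analysis of the target

Target 29 is built on a bicyclo[3.3.1]nonane made of ring A (C1–C2–C3–C4–C5–C9, the ketol ring) and ring B (C1–C8–C7–C6–C5–C9). Ring B is fused through C7–C8 to the cycloheptadiene ring C (C7, C10, C11, C12, C13, C14, C8), which carries the δ-lactone ring D (C11–C15H2–C16(=O)–O–C17(CH3)2–C12); the bridge carbon C9 is a spiro-epoxide. The locants are used only in this text: C1 is the ester-bearing bridgehead, C3 the carbinol carbon, C4 the ketone, C5 the methyl-bearing bridgehead, C8 the angular-methyl carbon, C10 the methyl-bearing diene carbon.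

There are six stereocentres. C1 and C5 are tied to each other by the bicycle. At C3 the hydroxyl is exo (away from ring B) and the methyl endo. At C8 the methyl is axial on ring B and anti to the C2–C3–C4 bridge. H-7 is trans to that methyl, so ring C is fused trans-diequatorially. At C9 the epoxide oxygen lies over ring A, syn to the C3 hydroxyl.

The sensitive groups are the tertiary α-ketol (acyloin shift, and cleavage while C9 is still a ketone), the spiro-epoxide and the tertiary allylic lactone C–O bond (acid), the electron-rich diene (electrophiles, oxidants), and the exocyclic alkene next to a free hydroxyl.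

The synthesis is hard for three reasons. Four ring carbons are fully substituted (C1, C3, C5, C8), with C1 and C8 adjacent. The seven-membered ring carries three different substituents on its diene (C10, C11, C12). H-7 sits next to a carbon that is sp2 in the target, so its configuration must be settled while C10 is still a ketone.

The strategy rests on one feature. C8, C7, C10, C12, C13 and C14, with the methyl on C8 and the three-carbon branch on C12, are the ring of a p-menthan-3-one oxidised at C10. The seventh ring atom, C11, which carries the lactone methylene, lies between C10 and C12. Inserting C11 as a carbene into the C10=C12 bond of the silyl dienol ether of such a ketone enlarges the ring and leaves bromine on C11 for attaching C15.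

## Retrosynthetic reasoning

**Epoxide (29 from 28).** The C9–O and CH2–O bonds are cut last, because the spiro-epoxide is the most acid-sensitive group and the free C3 hydroxyl of 28 is the one handle that tells the exocyclic alkene apart from the ring diene. The forward step has to deliver oxygen to the ring A face of the methylene only.

**Lactone (28 from 27).** The O–C17 bond is cut, leading back to an ester on C15 and an isopropenyl group on C12. The C17 oxygen then comes from the carboxyl group and no separate hydration is needed. Forward, acid has to generate the C17 cation and close the six-membered ring there and not at a ring carbon.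

**C11–C15 (27 from 26).** C11 is a fully substituted diene carbon, so its side chain is best attached by cross-coupling of an alkenyl bromide with a two-carbon zinc ester enolate. The coupling must tolerate the hindered C4 ketone and the ester.

**C10 methyl and the diene (26 from 24 through 25).** The C10–CH3 bond comes from 1,2-addition of a methyl nucleophile to the C10 ketone. Loss of water along C10–C11–C12–C13 then places the diene. Doing this before the coupling means the zinc enolate never meets the C10 ketone.

**Key disconnection (24 from 21 and 22).** C10–C11 and C11–C12 are cut together: C11 is removed as a carbene derived from 22, and the six-membered silyl dienol ether 21 remains. One operation gives the ring size, the C11=C12 alkene and the bromide. The forward step must pick the enol ether double bond out of three alkenes.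

**Enol ether (21 from 20).** The O–Si bonds are cut. Enone 20 (isopropylidene on C12) and its deconjugated isopropenyl isomer give the same dienol ether, so the conjugated, configurationally simpler ketone is carried.

**Ring-fusion hydrogen and ketol (20 from 18 via 19; 18 from 17; 17 from 16).** H-7 is introduced by protonation of a C7=C10 enol derivative and equilibration in the bicycle, where the trans fusion is clearly favoured. The C3–O bond is cut back to the C4 ketone enolate, which can only be attacked from the exo face. The C4 ketone comes from the alcohol.

**Exocyclic methylene (16 from 14 via 15; 14 from 13).** The C9=CH2 bond is cut to a C9 ketone. This has to be done while C4 is still a protected alcohol and C10 is masked, so that C9 is the only carbonyl present.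

**Ring A (13 from 11 and 4 via 12).** C1–C2 and C4–C5 are cut: a three-carbon enal is joined to the two α-carbons of the C9 ketone by Michael addition and aldol closure. The forward step must put the new bridge on the face of ring B opposite to the C8 methyl.

**Masking of C10 (11 from 10; 10 from 8 via 9).** The C10 ketone is converted into the C7=C10 silyl dienol ether. This hides the second ketone during five steps and makes C7 trigonal, which fixes the conformation that directs the Michael addition. The cis ring fusion left by the cycloaddition thereby becomes irrelevant.

**Ring B (8 from 2 and 7).** C1–C8 and C6–C7 are cut in a Diels–Alder sense. The quaternary C8 and its absolute configuration come from the terpene enone 2.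

**Starting materials.** 2 comes from 1 by allylic oxidation. 7 comes from 3 and 4 through 5 and 6.

## Alternatives that were turned down

**Alternative 1:** Here the cycloaddition that forms ring B (C1–C8 and C6–C7) is the strategic step: 7 adds to 2 under an aluminium Lewis acid pair to give the cis-fused adduct A1, which is the same compound as 8.
- For: it is convergent, builds the quaternary C8 from the chiral pool in one step, and belongs to a known class of cycloadditions between hindered partners. On this point it is as strong as anything here, and the present route uses it as step 5.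
- Against, as an organising idea: it answers only ring B. A1 has H-7 on the wrong face, lacks the three ring A carbons, and offers no plan for C11, the seven-membered ring or the handle for C15.
- Comparison: the chosen strategy keeps this opening and spends its one risky step on the ring enlargement that the cycloaddition leaves open.

**Alternative 2:** Ring A is traced back to a smaller ring. An alkoxide-induced α-ketol (acyloin) shift moves the C2 methylene from a carbinol carbon (the future C4) to an adjacent acetyl carbon (the future C3), enlarging a five-membered ring to the six-membered ketol ring of A2.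
- For: the shift is driven by strain release and places hydroxyl, methyl and ketone in their final positions in one step. On the ketol itself it is stronger than steps 11 and 12 here, which need an oxidation and an enolate hydroxylation.
- Against: the acetyl carbinol it needs is no easier to make than the bicyclo[3.3.1]nonanone that one annulation gives. Two groups could migrate from the carbinol carbon (C2 or the C5 bridgehead), and the C3 configuration depends on the acetyl rotamer. A2 still has a six-membered terpene ring, held as a dioxolane, so C11, ring C and ring D all remain.
- Comparison: its risk falls on a part of the molecule that ordinary chemistry reaches; the chosen route is two steps longer at the ketol but puts the risk on ring C.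

**Alternative 3:** The C12=C13 bond is cut. Ruthenium-alkylidene ring-closing metathesis would join an allyl group on C8 to the methylene of an α-substituted vinyl ketone chain on C7 and give cycloheptenone A3, with loss of the two terminal methylene groups.
- For: it is mild and tolerant of ketol and ester. The oxygenated C17 is already on C12 before the ring closes, so the lactone oxygen is placed without ambiguity, which is stronger than the acid-mediated step 19 here.
- Against: the p-menthane ring can no longer be used. C8 needs an allyl group and C7 a branched five-carbon chain with its own stereocentre, so C10–C14 must be assembled from small pieces. The metathesis must engage a 1,1-disubstituted enone alkene next to a silyloxy-isopropyl group. In A3 the carbonyl sits on C11, the carbon that has to carry C15, so a further carbonyl-to-carbon exchange follows.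
- Comparison: the chosen route takes six ring atoms from limonene and adds the seventh in one step, at the price of a less secure lactonisation.

Key step: step 15

## Route

Step 1
Reactants: 1 (S)-(−)-limonene
Product: 2 (R)-isopiperitenone
Conditions: Cr(CO)6 (0.3 equiv), t-BuOOH, MeCN, reflux
Reagents that add atoms: tert-butyl hydroperoxide, CC(C)(C)OO
Why: Chromium-catalysed allylic oxidation; hydrogen abstraction at the ring CH2 between the alkene CH and the stereocentre gives the more substituted allyl radical, and oxygenation at its secondary end gives the enone conjugated with the methyl-bearing carbon. The stereocentre is not touched (it becomes C6, R); the regioisomeric enone is removed by chromatography.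

Step 2
Reactants: 3 methyl acetate; 4 methacrolein
Product: 5 methyl 3-hydroxy-4-methylpent-4-enoate
Conditions: LiN(iPr)2, THF, −78 °C
Reagents that add atoms: none
Why: Aldol addition of the lithium ester enolate to the aldehyde carbonyl (1,2-addition); the racemic carbinol is oxidised in the next step.

Step 3
Reactants: 5 methyl 3-hydroxy-4-methylpent-4-enoate
Product: 6 methyl 4-methyl-3-oxopent-4-enoate
Conditions: Dess–Martin periodinane, NaHCO3, CH2Cl2, 0 → 23 °C
Reagents that add atoms: none
Why: Oxidation of the allylic alcohol to the β-keto ester under non-basic conditions, which spare the vinyl ketone from Michael self-condensation.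

Step 4
Reactants: 6 methyl 4-methyl-3-oxopent-4-enoate
Product: 7 silyloxy diene ester
Conditions: t-BuMe2SiOTf, Et3N, Et2O, 0 °C
Reagents that add atoms: tert-butyldimethylsilyl trifluoromethanesulfonate, CC(C)(C)[Si](C)(C)OS(=O)(=O)C(F)(F)F
Why: Soft enolisation and O-silylation of the β-keto ester give the 2-silyloxy diene, mainly as the Z isomer; the geometry is of no consequence because C1 is re-formed later.

Step 5
Reactants: 2 (R)-isopiperitenone; 7 silyloxy diene ester
Product: 8 cis-fused Diels–Alder adduct
Conditions: AlBr3 (0.3 equiv), AlMe3 (0.03 equiv), PhMe–CH2Cl2, −10 °C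
Reagents that add atoms: none
Why: Lewis-acid-promoted Diels–Alder reaction of a hindered 2-silyloxy diene with a β-substituted cyclohexenone; the ester-bearing enol ether terminus (C1) bonds to the enone β-carbon (C8) and the methylene terminus (C6) to the α-carbon (C7), while AlMe3 scavenges protic acid that would isomerise 2. Endo approach anti to the isopropenyl group should set C8, the only stereocentre of 8 that is kept; C1, C7 and C12 are reset or erased later.

Step 6
Reactants: 8 cis-fused Diels–Alder adduct
Product: 10 enone β-keto ester, via isopropenyl diketo ester 9 (not isolated)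
Conditions: Bu4NF, THF, 0 °C; then DBU, 23 °C
Reagents that add atoms: none
Why: Fluoride cleaves the silyl enol ether to the β-keto ester, and DBU moves the isopropenyl double bond into conjugation (β,γ- to α,β-unsaturated ketone). This removes the doubly activated hydrogen at C12, so H-7 is the only α-hydrogen left at the C10 ketone; C1, C5 and C7 are epimerisable here and are fixed later.

Step 7
Reactants: 10 enone β-keto ester
Product: 11 cross-conjugated silyl dienol ether
Conditions: LiN(iPr)2 (2.2 equiv), THF, −78 °C; t-BuMe2SiOTf (1.05 equiv); aq. NH4Cl
Reagents that add atoms: tert-butyldimethylsilyl trifluoromethanesulfonate, CC(C)(C)[Si](C)(C)OS(=O)(=O)C(F)(F)F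
Why: The first equivalent of amide base turns the β-keto ester into its enolate, which shields ring B; the second removes H-7, the α′-hydrogen of the enone, under kinetic control (amide bases deprotonate enones at α′ faster than at γ), and the more basic ketone dienolate is silylated on oxygen. C7 becomes trigonal, so both ring-fusion epimers of 10 converge, and the C10 carbonyl stays masked until step 13.

Step 8
Reactants: 11 cross-conjugated silyl dienol ether; 4 methacrolein
Product: 13 tricyclic ketol, via Michael adduct aldehyde 12 (not isolated)
Conditions: DBU (0.2 equiv), MeCN, 0 → 40 °C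
Reagents that add atoms: none
Why: Michael addition of the β-keto ester to the enal followed by intramolecular aldol addition of the C9 ketone (through C5) to the aldehyde, an α,α′-annulation to a bicyclo[3.3.1]nonan-9-one. With C7 trigonal the C8–C14 bond lies near the plane of the enol ether and the C8 methyl is pseudoaxial next to C1, so the acceptor should add to C1 anti to this methyl (sets C1). C5 is then fixed by the bridge; the configurations at C3 and C4 are removed in steps 11 and 12.

Step 9
Reactants: 13 tricyclic ketol
Product: 14 trimethylsilyl ether
Conditions: Me3SiCl, imidazole, CH2Cl2, 0 °C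
Reagents that add atoms: chlorotrimethylsilane, C[Si](C)(C)Cl
Why: Silylation of the secondary alcohol; the free β-hydroxy ketone would undergo retro-aldol cleavage under the basic olefination conditions.

Step 10
Reactants: 14 trimethylsilyl ether
Product: 16 methylene alcohol, via methylene trimethylsilyl ether 15 (not isolated)
Conditions: Ph3PCH3Br, KN(SiMe3)2, PhMe, 90 °C; then K2CO3, MeOH, 0 °C
Reagents that add atoms: methylenetriphenylphosphorane, C=P(c1ccccc1)(c1ccccc1)c1ccccc1
Why: Wittig methylenation of the only free ketone, which cannot enolise but lies between two quaternary carbons, hence the elevated temperature; ester, silyl ether and silyl dienol ether do not react with the ylide. Mild methanolysis then removes the alkyl trimethylsilyl ether and leaves the tetrasubstituted tert-butyldimethylsilyl dienol ether.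

Step 11
Reactants: 16 methylene alcohol
Product: 17 methylene ketone
Conditions: Dess–Martin periodinane, pyridine, CH2Cl2, 0 °C
Reagents that add atoms: none
Why: Oxidation of the secondary alcohol with buffering that the acid-labile dienol ether tolerates; C9 is no longer a ketone, so no cleavable 1,3-diketone arises.

Step 12
Reactants: 17 methylene ketone
Product: 18 α-ketol
Conditions: KN(SiMe3)2, THF, −78 → −40 °C; 2-(phenylsulfonyl)-3-phenyloxaziridine, −78 °C
Reagents that add atoms: 2-(phenylsulfonyl)-3-phenyloxaziridine, O=S(=O)(c1ccccc1)N1OC1c1ccccc1
Why: Enolate hydroxylation with an N-sulfonyloxaziridine; C4 is the only enolisable carbonyl and can enolise only toward C3. The oxidant should attack the potassium enolate from the exo face, away from ring B, which sets C3 with OH exo and CH3 endo as in the target.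

Step 13
Reactants: 18 α-ketol
Product: 20 enone ketol, via C7-epimeric enone ketol 19 (not isolated)
Conditions: Bu4NF, THF, 0 °C; then DBU, PhMe, 60 °C
Reagents that add atoms: none
Why: Fluoride releases the cross-conjugated dienolate, which is protonated at C7 to return the enone; DBU then equilibrates C7 through the same enolate. The epimer with C10 equatorial on the chair of ring B (H-7 endo, trans to the C8 methyl) should prevail, because the other holds C10 axial against C2 and C4; this sets C7.

Step 14
Reactants: 20 enone ketol
Product: 21 bis(trimethylsilyl) key precursor
Conditions: Me3SiOTf, Et3N, CH2Cl2, −78 → 0 °C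
Reagents that add atoms: trimethylsilyl trifluoromethanesulfonate, C[Si](C)(C)OS(=O)(=O)C(F)(F)F
Why: Soft enolisation: O-silylation of the enone and loss of a γ-hydrogen from an isopropylidene methyl give the conjugated silyl dienol ether (H-7 is endo and out of reach, C4 has no α-hydrogen). The tertiary alcohol is silylated in the same operation.

Step 15
Reactants: 21 bis(trimethylsilyl) key precursor; 22 bromoform
Product: 24 tricyclic 2-bromocyclohept-2-enone, via dibromocyclopropane 23 (not isolated)
Conditions: KOt-Bu, pentane, −30 → 23 °C
Reagents that add atoms: none
Why: KOt-Bu and 22 give dibromocarbene by α-elimination, and this electrophile adds in a concerted [2+1] step to the C10=C12 enol ether bond of 21 to give 23. In 23 the endo bromide ionises while the bond shared by the three- and six-membered rings (C10–C12) breaks in a disrotatory two-electron opening, assisted by the oxygen lone pair at C10 and the isopropenyl group at C12; bromide then removes the trimethylsilyl group to leave 24. The closest known reaction is the ring expansion of cyclic trimethylsilyl enol ethers with dihalocarbenes to 2-halocycloalk-2-enones. The seven-membered ring is closed by ring enlargement, not by cyclisation: C11 forms both its ring bonds (C10–C11, C11–C12) in the cheletropic addition and the larger ring appears when the shared bond is cleaved. No stereocentre is formed; the two cyclopropane centres of 23 vanish and C7 and C8 are not touched. The step needs chemoselectivity among three alkenes: the tetrasubstituted, oxygen-bearing double bond is by far the most nucleophilic, the isopropenyl group is only 1,1-disubstituted and twisted out of conjugation by allylic strain, and the C9 methylene lies between two quaternary carbons. The direction of opening is fixed by the ring fusion of 23, so the bromide ends on C11 and the alkene at C11=C12. The C4 ketone has no α-hydrogen and, like the neopentyl ester, is too hindered for the alkoxide at low temperature in pentane.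

Step 16
Reactants: 24 tricyclic 2-bromocyclohept-2-enone
Product: 25 tertiary allylic carbinol
Conditions: MeLi, CeCl3, THF, −78 °C
Reagents that add atoms: methyllithium, [Li]C
Why: 1,2-Addition of the weakly basic organocerium reagent to the conjugated ketone; the C4 ketone, flanked by two fully substituted carbons, and the neopentyl ester should not react at −78 °C. The carbinol configuration is immaterial, since it is removed in step 17.

Step 17
Reactants: 25 tertiary allylic carbinol
Product: 26 bromotriene
Conditions: Martin sulfurane, CH2Cl2, 0 °C
Reagents that add atoms: none
Why: Dehydration of the tertiary allylic alcohol through the allyl cation (E1); loss of H-13 from the C12 end gives the ring diene C10=C11–C12=C13, the more substituted product of a formal 1,4-elimination. Double-bond isomers, if formed, lead to the same allyl cation in step 19.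

Step 18
Reactants: 26 bromotriene
Product: 27 tert-butyl ester
Conditions: BrZnCH2CO2t-Bu (0.5 M in THF), Pd(PPh3)4 (5 mol %), THF, 60 °C
Reagents that add atoms: (2-tert-butoxy-2-oxoethyl)zinc bromide, CC(C)(C)OC(=O)C[Zn]Br
Why: Palladium-catalysed Negishi coupling of the alkenyl bromide with a Reformatsky reagent; the C10 ketone has already been converted, so the zinc enolate meets only the hindered C4 ketone and the neopentyl ester.

Step 19
Reactants: 27 tert-butyl ester
Product: 28 lactone alcohol
Conditions: CF3CO2H, CH2Cl2, 0 → 23 °C; aq. NaHCO3
Reagents that add atoms: none
Why: Acid-mediated lactonisation of an unsaturated ester: acid cleaves the tert-butyl ester and protonates the isopropenyl methylene to the tertiary allyl cation C17–C12–C13, which the carboxyl oxygen traps at C17 to close the δ-lactone. Closure at C13 would give a bridged lactone with a bridgehead alkene, and closure at C12 would give up the conjugated diene. The trimethylsilyl ether is cleaved under the same conditions.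

Step 20
Reactants: 28 lactone alcohol
Product: 29 CNP0605450.1
Conditions: VO(acac)2 (5 mol %), t-BuOOH, CH2Cl2, 0 → 23 °C
Reagents that add atoms: tert-butyl hydroperoxide, CC(C)(C)OO
Why: Vanadium-catalysed hydroxyl-directed epoxidation of the bishomoallylic tertiary alcohol: with ring A in a boat (endo methyl on C3) the C3 hydroxyl lies over the ring A face of the exocyclic alkene and delivers the peroxide there, which sets C9 with oxygen syn to the hydroxyl. The opposite face is screened by the axial C8 methyl, and the ring diene has no directing group.

## Compound list

1 | (S)-(−)-limonene, (4S)-1-methyl-4-(prop-1-en-2-yl)cyclohex-1-ene | CC1=CC[C@@H](C(C)=C)CC1 | starting material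
2 | (R)-isopiperitenone, (6R)-3-methyl-6-(prop-1-en-2-yl)cyclohex-2-en-1-one | CC1=CC(=O)[C@@H](C(C)=C)CC1 | intermediate
3 | methyl acetate | COC(C)=O | starting material
4 | methacrolein, 2-methylprop-2-enal | C=C(C)C=O | starting material
5 | methyl 3-hydroxy-4-methylpent-4-enoate (racemic) | COC(=O)CC(O)C(C)=C | intermediate
6 | methyl 4-methyl-3-oxopent-4-enoate | COC(=O)CC(=O)C(C)=C | intermediate
7 | methyl (2Z)-3-[(tert-butyldimethylsilyl)oxy]-4-methylpenta-2,4-dienoate | COC(=O)/C=C(\O[Si](C)(C)C(C)(C)C)C(C)=C | intermediate
8 | cis-fused Diels–Alder adduct: methyl 2-[(tert-butyldimethylsilyl)oxy]-3,8a-dimethyl-5-oxo-6-(prop-1-en-2-yl)-1,4,4a,5,6,7,8,8a-octahydronaphthalene-1-carboxylate; H-4a, CH3-8a and the isopropenyl group on one face, the ester on the other | COC(=O)[C@@H]1C(O[Si](C)(C)C(C)(C)C)=C(C)C[C@@H]2C(=O)[C@@H](C(C)=C)CC[C@]12C | intermediate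
9 | methyl 3,8a-dimethyl-2,5-dioxo-6-(prop-1-en-2-yl)decahydronaphthalene-1-carboxylate; C8a as in 8, other centres epimeric | COC(=O)C1C(=O)C(C)CC2C(=O)C(C(C)=C)CC[C@]12C | intermediate
10 | methyl 3,8a-dimethyl-2,5-dioxo-6-(propan-2-ylidene)decahydronaphthalene-1-carboxylate; C8a as in 8, epimers at C1, C3 and C4a | COC(=O)C1C(=O)C(C)CC2C(=O)C(=C(C)C)CC[C@]12C | intermediate
11 | methyl 5-[(tert-butyldimethylsilyl)oxy]-3,8a-dimethyl-2-oxo-6-(propan-2-ylidene)-1,2,3,4,6,7,8,8a-octahydronaphthalene-1-carboxylate; C8a as in 8 | COC(=O)C1C(=O)C(C)CC2=C(O[Si](C)(C)C(C)(C)C)C(=C(C)C)CC[C@]12C | intermediate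
12 | Michael adduct: 11 carrying a 2-methyl-3-oxopropyl group on C1, trans to CH3-8a | COC(=O)[C@@]1(CC(C)C=O)C(=O)C(C)CC2=C(O[Si](C)(C)C(C)(C)C)C(=C(C)C)CC[C@]12C | intermediate
13 | tricyclic ketol: bicyclo[3.3.1]nonan-9-one with CO2CH3 on C1, CH3 on C3, OH on C4, CH3 on C5 and CH3 on C8 (anti to the C2–C4 bridge), fused at C7–C8 to the ring C7=C10(OSiMe2t-Bu)–C12(=CMe2)–C13H2–C14H2; epimers at C3 and C4 | COC(=O)[C@]12CC(C)C(O)[C@](C)(CC3=C(O[Si](C)(C)C(C)(C)C)C(=C(C)C)CC[C@@]31C)C2=O | intermediate
14 | 4-O-trimethylsilyl ether of 13 | COC(=O)[C@]12CC(C)C(O[Si](C)(C)C)[C@](C)(CC3=C(O[Si](C)(C)C(C)(C)C)C(=C(C)C)CC[C@@]31C)C2=O | intermediate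
15 | 9-methylene analogue of 14 (C9=CH2 in place of C9=O) | COC(=O)[C@]12CC(C)C(O[Si](C)(C)C)[C@](C)(CC3=C(O[Si](C)(C)C(C)(C)C)C(=C(C)C)CC[C@@]31C)C2=C | intermediate
16 | 9-methylene alcohol: 15 with free hydroxyl on C4 | COC(=O)[C@]12CC(C)C(O)[C@](C)(CC3=C(O[Si](C)(C)C(C)(C)C)C(=C(C)C)CC[C@@]31C)C2=C | intermediate
17 | 9-methylene 4-ketone (C3 epimers) | COC(=O)[C@]12CC(C)C(=O)[C@](C)(CC3=C(O[Si](C)(C)C(C)(C)C)C(=C(C)C)CC[C@@]31C)C2=C | intermediate
18 | α-ketol: 17 with exo hydroxyl and endo methyl on C3 | COC(=O)[C@]12C[C@@](C)(O)C(=O)[C@](C)(CC3=C(O[Si](C)(C)C(C)(C)C)C(=C(C)C)CC[C@@]31C)C2=C | intermediate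
19 | enone ketol as mixture of C7 epimers (C10 ketone, isopropylidene on C12) | COC(=O)[C@]12C[C@@](C)(O)C(=O)[C@](C)(CC3C(=O)C(=C(C)C)CC[C@@]31C)C2=C | intermediate
20 | enone ketol with H-7 endo, trans to CH3 on C8 | COC(=O)[C@]12C[C@@](C)(O)C(=O)[C@](C)(C[C@H]3C(=O)C(=C(C)C)CC[C@@]31C)C2=C | intermediate
21 | key precursor: 3-O-trimethylsilyl ether carrying the C10=C12 trimethylsilyl dienol ether with isopropenyl on C12 | COC(=O)[C@]12C[C@@](C)(O[Si](C)(C)C)C(=O)[C@](C)(C[C@H]3C(O[Si](C)(C)C)=C(C(C)=C)CC[C@@]31C)C2=C | intermediate
22 | bromoform | BrC(Br)Br | starting material
23 | dibromocyclopropane: CBr2 bridging C10 and C12 of 21 | COC(=O)[C@]12C[C@@](C)(O[Si](C)(C)C)C(=O)[C@](C)(C[C@H]3C4(O[Si](C)(C)C)C(Br)(Br)C4(C(C)=C)CC[C@@]31C)C2=C | intermediate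
24 | tricyclic 2-bromocyclohept-2-enone: C10 ketone, bromine on C11, C11=C12, isopropenyl on C12 | COC(=O)[C@]12C[C@@](C)(O[Si](C)(C)C)C(=O)[C@](C)(C[C@H]3C(=O)C(Br)=C(C(C)=C)CC[C@@]31C)C2=C | intermediate
25 | tertiary allylic carbinol: CH3 and OH on C10 (epimers) | COC(=O)[C@]12C[C@@](C)(O[Si](C)(C)C)C(=O)[C@](C)(C[C@H]3C(C)(O)C(Br)=C(C(C)=C)CC[C@@]31C)C2=C | intermediate
26 | bromotriene: C10(CH3)=C11(Br)–C12(isopropenyl)=C13 | COC(=O)[C@]12C[C@@](C)(O[Si](C)(C)C)C(=O)[C@](C)(C[C@H]3C(C)=C(Br)C(C(C)=C)=CC[C@@]31C)C2=C | intermediate
27 | tert-butyl ester: CH2CO2t-Bu on C11 of the triene | COC(=O)[C@]12C[C@@](C)(O[Si](C)(C)C)C(=O)[C@](C)(C[C@H]3C(C)=C(CC(=O)OC(C)(C)C)C(C(C)=C)=CC[C@@]31C)C2=C | intermediate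
28 | lactone alcohol: ring D closed, free hydroxyl on C3, C9=CH2 | COC(=O)[C@]12C[C@@](C)(O)C(=O)[C@](C)(C[C@H]3C(C)=C4CC(=O)OC(C)(C)C4=CC[C@@]31C)C2=C | intermediate
29 | CNP0605450.1: 28 with the C9 spiro-epoxide, oxygen on the ring A side | COC(=O)[C@]12C[C@@](C)(O)C(=O)[C@](C)(C[C@H]3C(C)=C4CC(=O)OC(C)(C)C4=CC[C@@]31C)[C@]21CO1 | target

## Step count and least certain steps

Total step count: 20. Longest linear sequence: 19 steps (from 3 and 4 through 7 to 29); the branch from 1 has 17 steps.

**Step 15 (key step).** The most likely failure is loss of chemoselectivity, with carbene transfer to the terminal carbon of the isopropenyl group, the other nucleophilic end of a silyloxy diene. The alkoxide may also cleave the trimethylsilyl enol ether before the carbene arrives, which returns 20 on work-up. The fallback sets out from 21 and comes back at 27. Simmons–Smith cyclopropanation (Et2Zn, CH2I2), in which the zinc carbenoid is drawn to the silyl enol ether, should give the siloxycyclopropane F1. FeCl3 in DMF opens F1 by one-electron oxidation and cleavage of the shared bond to the β-chloro cycloheptanone F2, which is not isolated, and NaOAc in MeOH eliminates it to the cyclohept-2-enone F3. Iodine and pyridine then give the 2-iodo-enone F4. MeLi/CeCl3 leads to the iodo carbinol F5 and the sulfurane of step 17 to the iodotriene F6, which is coupled as in step 18 to give 27.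

**Step 7.** Regiocontrol in the second deprotonation may be lost: removal of a γ-hydrogen from an isopropylidene methyl instead of the hindered H-7 would give the conjugated dienol ether with C7 still tetrahedral and undefined. The fallback sets out from 10 and comes back at 11, and replaces the kinetic dianion by thermodynamic enol silylation. t-BuMe2SiCl, NaI and Et3N in MeCN at 60 °C should equilibrate toward the more highly substituted dienol ether and silylate the β-keto ester as well, giving the bis(silyl) compound F7. Brief K2CO3 in MeOH at 0 °C then cleaves only the vinylogous silyl ester and gives 11.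

**Step 5.** The strong Lewis acid may isomerise 2 to its achiral conjugated dienone before cycloaddition, which would erode enantiomeric purity, or the ester-deactivated diene may react too slowly with the β-substituted enone. The fallback sets out from 2 and 7 and comes back at 10. A Mukaiyama–Michael addition catalysed by Tf2NH in CH2Cl2 at −78 °C, with silyl transfer to the enone oxygen, should give the open adduct F8. Bu4NF then releases the ring enolate, which closes ring B by intramolecular Michael addition to the vinyl ketone and gives 9; DBU converts this to 10 as in step 6.

**Step 10.** The ylide may fail to add to the ketone between two quaternary carbons, and prolonged heating may strip the silyl ether and start retro-aldol cleavage. The fallback sets out from 14 and comes back at 16 by Peterson olefination. Me3SiCH2Li with CeCl3 at −78 °C should add to C9 and give the β-hydroxysilane F9. KH in THF then eliminates to 15, and methanolysis as in step 10 gives 16.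

**Step 19.** Under reversible ionisation the cation may take another course: closure to a five-membered lactone at C12 after protonation of C13, migration of the diene, or acid-promoted addition of the freed C3 hydroxyl to the C9 methylene. The fallback sets out from 27 and comes back at 28, and avoids free carbocations. Hg(OCOCF3)2 in MeCN at −20 °C should attack the unhindered isopropenyl terminus; the ester carbonyl closes on C17 with loss of the tert-butyl group, and aqueous NaCl gives the chloromercurio lactone F10. NaBH4 in aqueous NaOH removes mercury to give the silyl ether F11, and aqueous HF in MeCN frees the hydroxyl to give 28.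

## Further compounds

F1 | step 15 | siloxycyclopropane: CH2 bridging C10 and C12 of 21 | COC(=O)[C@]12C[C@@](C)(O[Si](C)(C)C)C(=O)[C@](C)(C[C@H]3C4(O[Si](C)(C)C)CC4(C(C)=C)CC[C@@]31C)C2=C
F2 | step 15 | β-chloro cycloheptanone: C10 ketone, C11H2, chlorine and isopropenyl on C12 | COC(=O)[C@]12C[C@@](C)(O[Si](C)(C)C)C(=O)[C@](C)(C[C@H]3C(=O)CC(Cl)(C(C)=C)CC[C@@]31C)C2=C
F3 | step 15 | cyclohept-2-enone: C10 ketone, C11H=C12, isopropenyl on C12 | COC(=O)[C@]12C[C@@](C)(O[Si](C)(C)C)C(=O)[C@](C)(C[C@H]3C(=O)C=C(C(C)=C)CC[C@@]31C)C2=C
F4 | step 15 | 2-iodocyclohept-2-enone: iodine on C11 | COC(=O)[C@]12C[C@@](C)(O[Si](C)(C)C)C(=O)[C@](C)(C[C@H]3C(=O)C(I)=C(C(C)=C)CC[C@@]31C)C2=C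
F5 | step 15 | iodo carbinol: CH3 and OH on C10, iodine on C11 | COC(=O)[C@]12C[C@@](C)(O[Si](C)(C)C)C(=O)[C@](C)(C[C@H]3C(C)(O)C(I)=C(C(C)=C)CC[C@@]31C)C2=C
F6 | step 15 | iodotriene: C10(CH3)=C11(I)–C12(isopropenyl)=C13 | COC(=O)[C@]12C[C@@](C)(O[Si](C)(C)C)C(=O)[C@](C)(C[C@H]3C(C)=C(I)C(C(C)=C)=CC[C@@]31C)C2=C
F7 | step 7 | bis(silyl) compound: 11 with the β-keto ester as its tert-butyldimethylsilyl enol ether | COC(=O)C1=C(O[Si](C)(C)C(C)(C)C)C(C)CC2=C(O[Si](C)(C)C(C)(C)C)C(=C(C)C)CC[C@]12C
F8 | step 5 | Mukaiyama–Michael adduct: silyl enol ether of the cyclohexanone carrying the acyclic keto ester on the quaternary carbon | COC(=O)C(C(=O)C(C)=C)[C@@]1(C)CC[C@H](C(C)=C)C(O[Si](C)(C)C(C)(C)C)=C1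
F9 | step 10 | β-hydroxysilane: 14 with OH and CH2SiMe3 on C9 | COC(=O)[C@]12CC(C)C(O[Si](C)(C)C)[C@](C)(CC3=C(O[Si](C)(C)C(C)(C)C)C(=C(C)C)CC[C@@]31C)C2(O)C[Si](C)(C)C
F10 | step 19 | chloromercurio lactone: ring D closed, CH2HgCl on C17, trimethylsilyl ether on C3 | COC(=O)[C@]12C[C@@](C)(O[Si](C)(C)C)C(=O)[C@](C)(C[C@H]3C(C)=C4CC(=O)OC(C)(C[Hg]Cl)C4=CC[C@@]31C)C2=C
F11 | step 19 | 3-O-trimethylsilyl ether of 28 | COC(=O)[C@]12C[C@@](C)(O[Si](C)(C)C)C(=O)[C@](C)(C[C@H]3C(C)=C4CC(=O)OC(C)(C)C4=CC[C@@]31C)C2=C
A1 | alternative 1 | cis-fused decalin silyl enol ether (same compound as 8) | COC(=O)[C@@H]1C(O[Si](C)(C)C(C)(C)C)=C(C)C[C@@H]2C(=O)[C@@H](C(C)=C)CC[C@]12C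
A2 | alternative 2 | bicyclo[3.3.1]nonane ketol with C9 methylene and the C10 ketone as its dioxolane | COC(=O)[C@]12C[C@@](C)(O)C(=O)[C@](C)(C[C@H]3C4(OCCO4)[C@@H](C(C)=C)CC[C@@]31C)C2=C
A3 | alternative 3 | tricyclic cyclohept-2-enone with the ketone on C11 and C17 as its triethylsilyl ether | COC(=O)[C@]12C[C@@](C)(O)C(=O)[C@](C)(C[C@H]3[C@H](C)C(=O)C(C(C)(C)O[Si](CC)(CC)CC)=CC[C@@]31C)C2=C
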